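The route rests on making the benzene ring itself, by cleaving the bond between the ring carbon bearing the C1 benzylic CH2 and its ortho neighbour. The key step exploits the 1,3,5-pattern of that ring: both ring oxygens are meta to the carbon carrying C1, so this carbon maps onto the C7 ketone of a linear 3,5,7-triketo ester and the oxygenated carbons onto C3 and C5. One base-mediated aldol–dehydration of triketo ester 14, in which the protected C2 and C8 carbinols (silyl ether, benzyl ether) already hang on C7, closes the ring as a 2,4-dihydroxybenzoate whose ester later differentiates the two phenols and is then lost as CO2.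

Key step: step 10

Assumption: chain atoms are numbered as in the target (C1 benzylic CH2, C2 acetoxy carbon, C8 free carbinol); salen = N,N′-bis(3,5-di-tert-butylsalicylidene)cyclohexane-1,2-diaminate, and (S,S)-Co(salen)(OAc) is taken to hydrolyse the (R)-enantiomer of a 2-alkyloxirane faster, which a chiral GC check on 2 should confirm before step 2.

Step 1
Reactants: 1 (±)-2-pentyloxirane (racemic 1,2-epoxyheptane)
Product: 2 (S)-2-pentyloxirane
Conditions: (S,S)-Co(salen)(OAc) (0.5 mol%), H2O (0.55 equiv), neat, 0 °C → rt; distillation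
Reagents that add atoms: none
Why: Jacobsen hydrolytic kinetic resolution, in which the chiral trivalent cobalt complex should open the (R)-epoxide with water much faster, so that the volatile (S)-epoxide, whose stereocentre becomes C8 of the target, is distilled from the diol in high enantiomeric purity.

Step 2
Reactants: 2 (S)-2-pentyloxirane; 3 6-bromohex-1-ene
Product: 5 (S)-tridec-1-en-8-ol, via hex-5-enylmagnesium bromide 4 (not isolated)
Conditions: 3, Mg, THF, rt; then CuI (10 mol%), 2, THF, −30 → 0 °C; cold 1 M HCl work-up
Reagents that add atoms: none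
Why: Copper-catalysed Grignard opening of a terminal epoxide is an SN2 attack at the unsubstituted CH2, so the carbinol carbon is not involved and keeps the S configuration.

Step 3
Reactants: 5 (S)-tridec-1-en-8-ol
Product: 6 (S)-8-(benzyloxy)tridec-1-ene
Conditions: NaH, BnBr, Bu4NI (cat.), THF/DMF, 0 °C → rt
Reagents that add atoms: benzyl bromide, BrCc1ccccc1
Why: Williamson ether synthesis on the sodium alkoxide leaves the C–O bond of the stereocentre intact, and the benzyl ether should survive every later step until the final hydrogenolysis.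

Step 4
Reactants: 6 (S)-8-(benzyloxy)tridec-1-ene
Product: 7 (S)-8-(benzyloxy)tridecan-2-one
Conditions: PdCl2 (10 mol%), CuCl (1 equiv), O2 (1 atm), DMF/H2O 7:1, rt
Reagents that add atoms: water, O
Why: Tsuji–Wacker oxidation of a terminal alkene gives the methyl ketone by Markovnikov hydroxypalladation, and the remote benzyl ether does not interfere.

Step 5
Reactants: 7 (S)-8-(benzyloxy)tridecan-2-one
Product: 8 methyl (S)-9-(benzyloxy)-3-oxotetradecanoate
Conditions: NaH (2.5 equiv), (MeO)2CO (4 equiv), THF, reflux; cold 1 M HCl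
Reagents that add atoms: dimethyl carbonate, COC(=O)OC
Why: Claisen-type C-acylation of a methyl ketone with a dialkyl carbonate takes place at the less hindered methyl group and is driven by formation of the β-keto ester enolate.

Step 6
Reactants: 8 methyl (S)-9-(benzyloxy)-3-oxotetradecanoate
Product: 9 methyl (3R,9S)-9-(benzyloxy)-3-hydroxytetradecanoate
Conditions: H2 (10 bar), RuCl2[(R)-BINAP] (0.5 mol%), MeOH, 60 °C
Reagents that add atoms: none
Why: Noyori asymmetric hydrogenation of a β-keto ester, in which the (R)-BINAP ligand directs hydride to one face of the ester-chelated ketone and so sets C3 (the later C2 of the target) as R under catalyst control, while this ruthenium catalyst does not cleave benzyl ethers.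

Step 7
Reactants: 9 methyl (3R,9S)-9-(benzyloxy)-3-hydroxytetradecanoate
Product: 10 (3R,9S)-9-(benzyloxy)-3-hydroxy-N-methoxy-N-methyltetradecanamide
Conditions: MeNH(OMe)·HCl (2.5 equiv), iPrMgCl (6 equiv), THF, −20 → 0 °C; cold 1 M HCl
Reagents that add atoms: N,O-dimethylhydroxylamine hydrochloride, CNOC.Cl
Why: Weinreb amide formation by aminolysis of the ester with the magnesium amide runs on the magnesium alkoxide of the free β-hydroxy ester, which can neither eliminate nor epimerise.

Step 8
Reactants: 10 (3R,9S)-9-(benzyloxy)-3-hydroxy-N-methoxy-N-methyltetradecanamide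
Product: 11 (3R,9S)-9-(benzyloxy)-N-methoxy-N-methyl-3-[(triisopropylsilyl)oxy]tetradecanamide
Conditions: iPr3SiOTf (1.3 equiv), 2,6-lutidine (2 equiv), CH2Cl2, 0 °C → rt
Reagents that add atoms: triisopropylsilyl trifluoromethanesulfonate, CC(C)[Si](OS(=O)(=O)C(F)(F)F)(C(C)C)C(C)C
Why: O-silylation with a silyl triflate and a hindered pyridine base proceeds with retention, and the bulky triisopropylsilyl ether is chosen because it should resist β-elimination in steps 9 and 10 and hot hydroxide in step 12.

Step 9
Reactants: 11 (3R,9S)-9-(benzyloxy)-N-methoxy-N-methyl-3-[(triisopropylsilyl)oxy]tetradecanamide; 12 methyl 3,5-dioxohexanoate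
Product: 14 methyl (9R,15S)-15-(benzyloxy)-3,5,7-trioxo-9-[(triisopropylsilyl)oxy]icosanoate, via trilithium trianion 13 (not isolated)
Conditions: 12 (2 equiv), LiN(iPr)2 (3.0 equiv per 12), THF, −78 → 0 °C; then 11, −78 → −20 °C; AcOH, −78 °C; crude used at once
Reagents that add atoms: none
Why: Polyanion C-acylation of the Harris type, in which the terminal carbanion (C6) of the trianion is its most nucleophilic site and adds once to the Weinreb amide, whose chelated tetrahedral adduct collapses only on quenching, so that the triketo ester should form without over-addition.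

Step 10
Reactants: 14 methyl (9R,15S)-15-(benzyloxy)-3,5,7-trioxo-9-[(triisopropylsilyl)oxy]icosanoate
Product: 16 methyl 6-[(2R,8S)-8-(benzyloxy)-2-[(triisopropylsilyl)oxy]tridecyl]-2,4-dihydroxybenzoate, via cyclic aldol adduct 15 (not isolated)
Conditions: K2CO3 (3 equiv), MeOH, 0 °C → rt; then AcOH to pH 5, rt
Reagents that add atoms: none
Why: Carbonate generates the polyenolate, whose C2 carbon (flanked by the ester and the C3 carbonyl) adds to the C7 ketone to give the cyclic aldol 15, which loses water by E1cB and tautomerises twice to the arene, so that the C2–C7 bond becomes the sixth bond of the benzene ring. The closest known reaction type is the biomimetic aldol cyclisation–aromatisation of 3,5,7-triketo esters to 6-alkyl-2,4-dihydroxybenzoates (Harris cyclisation), the laboratory counterpart of the polyketide synthase ring closure. The single ring is closed in the 6-(enolendo)-exo-trig mode. No stereocentre is created, the two transient ring stereocentres of 15 disappear on aromatisation, and C9 and C15 lie outside the reacting array and keep their configuration. The step needs chemoselectivity for the C2-to-C7 aldol over the C6-to-C1 Claisen closure, over O-acylation to a pyranone and over E1cB loss of the C9 silyloxy group. A protic, magnesium-free carbonate medium leaves the ester unactivated and lets the irreversible aromatisation drain the reversible aldol, while the bulky triisopropylsilyloxy group, a poor leaving group next to an already enolised chain, should resist elimination.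

Step 11
Reactants: 16 methyl 6-[(2R,8S)-8-(benzyloxy)-2-[(triisopropylsilyl)oxy]tridecyl]-2,4-dihydroxybenzoate
Product: 17 methyl 6-[(2R,8S)-8-(benzyloxy)-2-[(triisopropylsilyl)oxy]tridecyl]-2-hydroxy-4-methoxybenzoate
Conditions: MeI (1.2 equiv), K2CO3 (1.5 equiv), acetone, rt
Reagents that add atoms: iodomethane, CI
Why: Williamson O-methylation should be selective for the 4-hydroxyl, the more acidic and unhindered phenol para to the ester, because the 2-hydroxyl is tied up in a hydrogen bond to the ester carbonyl.

Step 12
Reactants: 17 methyl 6-[(2R,8S)-8-(benzyloxy)-2-[(triisopropylsilyl)oxy]tridecyl]-2-hydroxy-4-methoxybenzoate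
Product: 19 3-[(2R,8S)-8-(benzyloxy)-2-[(triisopropylsilyl)oxy]tridecyl]-5-methoxyphenol, via carboxylic acid 18 (not isolated)
Conditions: KOH (10 equiv), EtOH/H2O 4:1, 85 °C; then 1 M HCl to pH 3, 0 °C, extraction into toluene, reflux
Reagents that add atoms: none
Why: Saponification followed by protodecarboxylation of the ortho-hydroxy, para-methoxy benzoic acid (ipso protonation of the electron-rich ring, as with orsellinic acids) removes the ester carbon, and it is run while the C2 oxygen is still silylated so that no hydroxyl is free to lactonise onto the ester as a dihydroisocoumarin.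

Step 13
Reactants: 19 3-[(2R,8S)-8-(benzyloxy)-2-[(triisopropylsilyl)oxy]tridecyl]-5-methoxyphenol
Product: 20 3-[(2R,8S)-8-(benzyloxy)-2-hydroxytridecyl]-5-methoxyphenol
Conditions: Bu4NF (3 equiv), THF, rt → 45 °C; H2O work-up
Reagents that add atoms: none
Why: Fluoride-mediated desilylation, driven by the strong Si–F bond, frees the C2 alcohol without touching its C–O bond, the benzyl ether or the aryl methyl ether.

Step 14
Reactants: 20 3-[(2R,8S)-8-(benzyloxy)-2-hydroxytridecyl]-5-methoxyphenol
Product: 22 (2R,8S)-8-(benzyloxy)-1-(3-hydroxy-5-methoxyphenyl)tridecan-2-yl acetate, via diacetate 21 (not isolated)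
Conditions: Ac2O (3 equiv), Et3N (4 equiv), DMAP (5 mol%), CH2Cl2, 0 °C → rt; then pyrrolidine (5 equiv), 0 °C → rt
Reagents that add atoms: acetic anhydride, CC(=O)OC(C)=O
Why: DMAP-catalysed acetylation esterifies both hydroxyls with retention at C2, and the aryl acetate, an activated ester with a phenoxide leaving group, is then removed selectively by aminolysis, which should not touch the secondary alkyl acetate at room temperature.

Step 15
Reactants: 22 (2R,8S)-8-(benzyloxy)-1-(3-hydroxy-5-methoxyphenyl)tridecan-2-yl acetate
Product: 23 (2R,8S)-8-hydroxy-1-(3-hydroxy-5-methoxyphenyl)tridecan-2-yl acetate (CNP0415796.1)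
Conditions: H2 (1 atm), 10% Pd/C, EtOAc, rt
Reagents that add atoms: none
Why: Catalytic hydrogenolysis cleaves only the benzylic C–O bond of the benzyl ether, leaving the non-benzylic C2 acetate, the phenol, the aryl methyl ether and both stereocentres unchanged.

Compound list
1 | (±)-2-pentyloxirane (racemic 1,2-epoxyheptane) | CCCCCC1CO1 | starting material
2 | (S)-2-pentyloxirane | CCCCC[C@H]1CO1 | intermediate
3 | 6-bromohex-1-ene | C=CCCCCBr | starting material
4 | hex-5-enylmagnesium bromide | C=CCCCC[Mg]Br | intermediate (not isolated)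
5 | (S)-tridec-1-en-8-ol | CCCCC[C@H](O)CCCCCC=C | intermediate
6 | (S)-8-(benzyloxy)tridec-1-ene | CCCCC[C@H](OCc1ccccc1)CCCCCC=C | intermediate
7 | (S)-8-(benzyloxy)tridecan-2-one | CCCCC[C@H](OCc1ccccc1)CCCCCC(C)=O | intermediate
8 | methyl (S)-9-(benzyloxy)-3-oxotetradecanoate | CCCCC[C@H](OCc1ccccc1)CCCCCC(=O)CC(=O)OC | intermediate
9 | methyl (3R,9S)-9-(benzyloxy)-3-hydroxytetradecanoate | CCCCC[C@H](OCc1ccccc1)CCCCC[C@H](CC(=O)OC)O | intermediate
10 | (3R,9S)-9-(benzyloxy)-3-hydroxy-N-methoxy-N-methyltetradecanamide | CCCCC[C@H](OCc1ccccc1)CCCCC[C@H](CC(=O)N(C)OC)O | intermediate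
11 | (3R,9S)-9-(benzyloxy)-N-methoxy-N-methyl-3-[(triisopropylsilyl)oxy]tetradecanamide | CCCCC[C@H](OCc1ccccc1)CCCCC[C@H](CC(=O)N(C)OC)O[Si](C(C)C)(C(C)C)C(C)C | intermediate
12 | methyl 3,5-dioxohexanoate | COC(=O)CC(=O)CC(C)=O | starting material
13 | trilithium trianion of methyl 3,5-dioxohexanoate | [Li+].[Li+].[Li+].COC(=O)[CH-]C(=O)[CH-]C(=O)[CH2-] | intermediate (not isolated)
14 | methyl (9R,15S)-15-(benzyloxy)-3,5,7-trioxo-9-[(triisopropylsilyl)oxy]icosanoate | CCCCC[C@H](OCc1ccccc1)CCCCC[C@H](CC(=O)CC(=O)CC(=O)CC(=O)OC)O[Si](C(C)C)(C(C)C)C(C)C | intermediate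
15 | methyl 2-[(2R,8S)-8-(benzyloxy)-2-[(triisopropylsilyl)oxy]tridecyl]-2-hydroxy-4,6-dioxocyclohexane-1-carboxylate (ring stereocentres undefined) | CCCCC[C@H](OCc1ccccc1)CCCCC[C@H](CC1(O)CC(=O)CC(=O)C1C(=O)OC)O[Si](C(C)C)(C(C)C)C(C)C | intermediate (not isolated)
16 | methyl 6-[(2R,8S)-8-(benzyloxy)-2-[(triisopropylsilyl)oxy]tridecyl]-2,4-dihydroxybenzoate | CCCCC[C@H](OCc1ccccc1)CCCCC[C@H](Cc1cc(O)cc(O)c1C(=O)OC)O[Si](C(C)C)(C(C)C)C(C)C | intermediate
17 | methyl 6-[(2R,8S)-8-(benzyloxy)-2-[(triisopropylsilyl)oxy]tridecyl]-2-hydroxy-4-methoxybenzoate | CCCCC[C@H](OCc1ccccc1)CCCCC[C@H](Cc1cc(OC)cc(O)c1C(=O)OC)O[Si](C(C)C)(C(C)C)C(C)C | intermediate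
18 | 6-[(2R,8S)-8-(benzyloxy)-2-[(triisopropylsilyl)oxy]tridecyl]-2-hydroxy-4-methoxybenzoic acid | CCCCC[C@H](OCc1ccccc1)CCCCC[C@H](Cc1cc(OC)cc(O)c1C(=O)O)O[Si](C(C)C)(C(C)C)C(C)C | intermediate (not isolated)
19 | 3-[(2R,8S)-8-(benzyloxy)-2-[(triisopropylsilyl)oxy]tridecyl]-5-methoxyphenol | CCCCC[C@H](OCc1ccccc1)CCCCC[C@H](Cc1cc(O)cc(OC)c1)O[Si](C(C)C)(C(C)C)C(C)C | intermediate
20 | 3-[(2R,8S)-8-(benzyloxy)-2-hydroxytridecyl]-5-methoxyphenol | CCCCC[C@H](OCc1ccccc1)CCCCC[C@H](Cc1cc(O)cc(OC)c1)O | intermediate
21 | 3-[(2R,8S)-2-acetoxy-8-(benzyloxy)tridecyl]-5-methoxyphenyl acetate | CCCCC[C@H](OCc1ccccc1)CCCCC[C@H](Cc1cc(OC(C)=O)cc(OC)c1)OC(C)=O | intermediate (not isolated)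
22 | (2R,8S)-8-(benzyloxy)-1-(3-hydroxy-5-methoxyphenyl)tridecan-2-yl acetate | CCCCC[C@H](OCc1ccccc1)CCCCC[C@H](Cc1cc(O)cc(OC)c1)OC(C)=O | intermediate
23 | (2R,8S)-8-hydroxy-1-(3-hydroxy-5-methoxyphenyl)tridecan-2-yl acetate | CCCCC[C@H](O)CCCCC[C@H](Cc1cc(O)cc(OC)c1)OC(C)=O | target

Total step count: 15. Longest linear sequence: 15 steps (1 to 23); 3 and 12 are purchased.

Steps most likely to fail

Step 10. The polyenolate may close in the Claisen sense or through oxygen, giving an acylphloroglucinol or a pyranone, or the silyloxy group may be lost by E1cB before the aldol takes place. The fallback gives up the ring construction and attaches a purchased arene; it sets out from 6 and comes back at 20. Epoxidation of the terminal alkene of 6 with mCPBA in CH2Cl2 should give 2-[(6S)-6-(benzyloxy)undecyl]oxirane F1 as a mixture of both epimers at the oxirane carbon. Hydrolytic kinetic resolution with (R,R)-Co(salen)(OAc) and 0.55 equiv of water should leave (2R)-2-[(6S)-6-(benzyloxy)undecyl]oxirane F2. Purchased 3,5-dimethoxyphenylmagnesium chloride with catalytic CuI in THF at −30 °C should open F2 at its CH2 to give (2R,8S)-8-(benzyloxy)-1-(3,5-dimethoxyphenyl)tridecan-2-ol F3. NaSEt in DMF at 140 °C should remove one aryl methyl group only, since the phenoxide formed shields the second ether, and this gives 20, which goes on through steps 14 and 15.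

Step 9. Proton transfer from the α-CH2 of the Weinreb amide to the strongly basic trianion (with loss of silanolate), or O-acylation in place of C-acylation, may consume the amide. The fallback makes the C6–C7 bond by aldol addition and restores the ketone afterwards; it sets out from 11 and comes back at 14. Reduction of 11 with iBu2AlH in THF at −78 °C should give (3R,9S)-9-(benzyloxy)-3-[(triisopropylsilyl)oxy]tetradecanal F4. Trianion 13 should add through its terminal carbon to this far more electrophilic aldehyde at −78 °C to give methyl (9R,15S)-15-(benzyloxy)-7-hydroxy-3,5-dioxo-9-[(triisopropylsilyl)oxy]icosanoate F5 as both C7 epimers, which is of no consequence. Oxidation of the C7 carbinol with Dess–Martin periodinane in CH2Cl2 should then give 14.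

Step 12. Hydroxide may attack the hindered, phenoxide-deactivated acyl carbon too slowly, or forcing conditions may strip the silyl ether, after which the free alkoxide lactonises onto the ester. The fallback cleaves the ester at its O–CH3 bond by SN2 dealkylation, so that neither attack at the acyl carbon nor hydroxide is needed; it sets out from 17 and comes back at 18. LiI (5 equiv) in pyridine at reflux should give the lithium salt of acid 18, which is acidified and warmed in toluene as in step 12 to lose CO2 and give 19.

Further compounds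
F1 | step 10 | 2-[(6S)-6-(benzyloxy)undecyl]oxirane (both epimers at the oxirane carbon) | CCCCC[C@H](OCc1ccccc1)CCCCCC1CO1
F2 | step 10 | (2R)-2-[(6S)-6-(benzyloxy)undecyl]oxirane | CCCCC[C@H](OCc1ccccc1)CCCCC[C@@H]1CO1
F3 | step 10 | (2R,8S)-8-(benzyloxy)-1-(3,5-dimethoxyphenyl)tridecan-2-ol | CCCCC[C@H](OCc1ccccc1)CCCCC[C@H](Cc1cc(OC)cc(OC)c1)O
F4 | step 9 | (3R,9S)-9-(benzyloxy)-3-[(triisopropylsilyl)oxy]tetradecanal | CCCCC[C@H](OCc1ccccc1)CCCCC[C@H](CC=O)O[Si](C(C)C)(C(C)C)C(C)C
F5 | step 9 | methyl (9R,15S)-15-(benzyloxy)-7-hydroxy-3,5-dioxo-9-[(triisopropylsilyl)oxy]icosanoate (both C7 epimers) | CCCCC[C@H](OCc1ccccc1)CCCCC[C@H](CC(O)CC(=O)CC(=O)CC(=O)OC)O[Si](C(C)C)(C(C)C)C(C)C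
F0 | step 12 | none | none
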